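In a one-step world with the reagent held steady, E falls at a steady fractional rate, so w, the negative logarithm of the fraction of E left, climbs on a straight line from the first minute.

the same everywhere: E 0.010 M
- Tuesday's: X 0.056 M; run made earlier
- Wednesday's: X 0.088 M; run made earlier
- flask: X 0.0400 M; time 4.0 h

| run | time / h | L / % | E / % |
|---|---|---|---|
| Tuesday's | 0.333 | 1 | 99 |
| Tuesday's | 0.500 | 2 | 97 |
| Tuesday's | 0.667 | 2 | 95 |
| Tuesday's | 1.00 | 3 | 94 |
| Tuesday's | 1.50 | 11 | 83 |
| Tuesday's | 2.50 | 16 | 76 |
| Tuesday's | 4.00 | 26 | 55 |
| Wednesday's | 0.333 | 0 | 99 |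
| Wednesday's | 0.500 | 3 | 96 |
| Wednesday's | 0.667 | 4 | 97 |
| Wednesday's | 1.00 | 6 | 93 |
| Wednesday's | 1.50 | 7 | 86 |
| Wednesday's | 2.50 | 16 | 74 |
| Wednesday's | 4.00 | 30 | 56 |

(each reading ± 1.5 percentage points)

- solid, in amounts per volume of the solution: X
- at the start none of X is in solution
- G is what X becomes in solution

- how much L there is at 4.0 h, in percent of the E charged
- concentration of G in solution at 4.0 h, in percent of saturation

Averaging both runs, we read w as 0.0672 at 1.00 h, 0.288 at 2.50 h and 0.589 at 4.00 h. The slope averages 0.0672 h⁻¹ up to the first of these readings, then reads 0.147 h⁻¹ and finally 0.201 h⁻¹. So the curve starts flat, bends upward, and is still steepening at the last reading. It shows no level, and we take that as cG still rising. We put no figure on how near cG stands to saturation.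

Both runs end alike, with E at 55.5% despite different X. If each E takes one G, the 0.00445 M of E lost in those runs is less than the 0.0400 M of X charged to this flask, so we keep that E for this flask.

The quantity we carry is the L share, L formed per E lost, the selectivity, which we read from both runs at 4.00 h as 62.9%. Our reckoning for this flask is therefore 28.0% of L.

The forecast gives 26% of L and 90% of saturation, reasoning that “the extra solid does little”.

The flask gives 29.1% of L and 45.4% of saturation.

    E + G → Q (k = 35.1 L mol⁻¹ h⁻¹)
    E + G → L (k = 70.0 L mol⁻¹ h⁻¹)
    X ⇌ G, rate k3*(cs3 - [G]) while solid is left; crystals form when [G] > cs3 (solubility = 4.10 mM, k = 0.570 h⁻¹)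

At 4.00 h this flask holds 56% of the E charged, so its L share comes to 66.1%. The neighbouring flask is the same, but with 0.040 M of E. At 4.00 h it has 80.9% of its E left, so 19.1% is lost. Our L share of 62.9% turns that loss into 12.0%, and the neighbouring flask holds 12.7% of L.

The readings are simulated for substances that don't exist, and the scatter is random.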